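## Structural features

The target consists of two six-membered rings joined through a single methylene carbon: ring A, a 6-ethyl-4-hydroxy-5-methyl-2-pyrone bonded through C3, and ring B, a hexasubstituted benzene. Counted from the bridge carbon C1, ring B carries a hydroxyl at C2, a prenyl group at C3, a hydroxyl at C4, an isobutyryl group at C5 and a methoxy group at C6. Each of the three carbons lying between oxygens therefore bears a different carbon substituent. There is no stereocentre and no alkene geometry to set, because the prenyl double bond ends in two identical methyl groups; the problem is purely one of regiochemistry on ring B. Three elements are fragile: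
- the prenyl group flanked by two phenolic hydroxyls closes to a 2,2-dimethylchroman under acid and rules out hydrogenolysis;
- the methyl ether ortho to the ketone is cleaved by strong Lewis acids;
- the 4-hydroxy-2-pyrone is an acidic vinylogous acid whose C3 tends to react twice with one-carbon electrophiles.

The real difficulty is bringing the prenyl group to C3 without O-alkylation, double alkylation or dearomatisation. The key step exploits the oxygen on C4: its two ortho carbons are C5, blocked by the isobutyryl group, and C3, so an allyl group carried on this oxygen can be delivered only to C3. Its hydrogen bond to the ketone also sets it apart from the oxygen on C2 when the two must be distinguished.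

## Logic of the disconnections

20 is cut on both sides of the bridge carbon, at the bond to C3 of ring A and at the bond to ring B, which leads to 11, 16 and the one-carbon electrophile 17. Both neighbours of the bridge are carbon nucleophiles by nature: C3 of a vinylogous acid, and the last unsubstituted carbon of a phenol that is ortho to one free hydroxyl and para to the other. The cut divides the molecule into two fragments of similar size and leaves no protecting group on 20. The forward step must commit the one-carbon unit to 16 first (as 18, then 19), then have 11 capture it at carbon faster than a second molecule of 16 does, in a medium that never turns acidic.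

11 is taken back to 10 by placing a silyl group on the non-chelated oxygen. No skeletal bond is cut. The silyl ether keeps that oxygen silent in the earlier steps, and the free hydroxyl is wanted in the last step because it activates the neighbouring ring carbon. The forward step must cleave the O–Si bond near neutrality so that the prenylphenol does not cyclise.

10 is cut at the bond between ring carbon C3 and the prenyl CH2 and reconnected through the chelated oxygen, which gives 8 (passing through 9 in the forward direction). This converts a difficult intermolecular C-alkylation into an intramolecular delivery with only one possible destination. The gain is a substrate whose ring carries oxygen and acyl substituents only. The forward step must be a clean thermal [3,3] shift with allyl inversion, without loss of the tertiary allyl group and without acid.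

8 is cut at the O–C(CH3)2 bond into 4 and 7, and 7 goes back to 5. A tertiary allyl ether cannot be made by simple substitution, so the bond is assigned to π-allyl chemistry. The forward step must attack the more substituted allyl terminus and must use the only free oxygen of 4, which is hydrogen-bonded and hindered.

4 is taken back to 3 by removing the silyl group, and 3 is cut at the aryl–carbonyl bond into 1 and 2. This reaches two commercial compounds in two operations. The acylation must go to the carbon between a hydroxyl and the methoxy group, not to the carbon between the two hydroxyls, and the silylation must pick the hydroxyl that is not hydrogen-bonded to the ketone.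

16 is cut at C4–C5 and at O1–C2 into 13 and 14, and 13 goes back to 12. The three-carbon diacyl unit and the symmetrical ketone give the pyrone substitution pattern without any regiochemical choice. The forward step needs C-acylation of the enol ether before lactonisation.

## Other disconnections considered

Alternative 1: The cut runs through ring A, at C4–C5 and O1–C2 of the pyrone, so that ring A is assembled last on a ring B that already holds the bridge carbon as an arylmethylmalonyl unit. In the forward key step, 13 would be C-acylated by the dichloride A2 and the enol oxygen would then close the lactone, giving the bis-MOM ether A1; acid would then free the two phenols.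
- In favour: the bridge carbon is fixed to ring B before the pyrone exists, so a one-carbon electrophile never meets a free 4-hydroxypyrone and the pyrone cannot double up on one methylene. On this point the alternative is the better of the two. The ring closure is the same reaction type as step 8 of the chosen plan, so the two are equal in mechanistic confidence there.
- Against: A2 has to be made from a benzylic electrophile of ring B by malonate alkylation, hydrolysis and chlorination, and both the chlorination and the annulation liberate strong acid in the presence of two MOM acetals and the prenyl alkene. Monosubstituted malonyl chlorides also drift to acylketenes, which oligomerise. The final MOM removal needs acid exactly where the ortho-prenylphenol closes to a chroman.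
- Comparison: the alternative does not touch the prenyl problem, which would still have to be solved on ring B, for example by the rearrangement of the chosen plan. It is estimated to add four or more operations to the advanced ring-B fragment, where the chosen plan spends one (step 9).

Alternative 2: The cut removes the aryl–acyl C–C bond and the aryl C–O bond of the chelated hydroxyl and takes both back to an aryne. In the forward key step, a fluoride source would convert the silyl triflate A4 into the aryne A5. Isobutyric acid A6 would add through oxygen at the aryne carbon remote from the methoxy group, and the aryl anion formed next to the methoxy group would take over the acyl group through a four-membered transition state, giving A3.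
- In favour: the acyl and hydroxyl groups are placed in one step with a sense of addition dictated by the methoxy group, and the regiochemical ambiguity of the Friedel–Crafts acylation in step 1 is avoided. On this point the alternative is the better of the two.
- Against: A4 is itself pentasubstituted and must already carry the prenyl group, so the central problem is only moved to an earlier, less biased ring. Its triflate oxygen sits on the very carbon that becomes the chelated phenol, so one C–O bond is broken and rebuilt. The prenyl group stands next to the aryne and offers allylic hydrogens and a π bond for an intramolecular ene pathway. Proton transfer from A6 to the aryl anion competes with the acyl shift and would stop at the aryl ester. The branched acyl group slows the four-centre transfer.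
- Comparison: the chosen plan installs the ketone first and then uses it twice, as a blocking group and as a hydrogen-bond acceptor that differentiates the two oxygens. The alternative cannot use it that way because the ketone arrives after the prenyl group. The two plans are equal in needing one protecting group on the non-chelated oxygen, but the MOM group of A3 must leave under acid whereas the silyl group of the chosen plan leaves with fluoride. Preparing A4 is estimated to cost several more steps than steps 1, 2 and 4 together.

Alternative 3: The cut is the single bond between pyrone C3 and the bridge CH2, with the bridge carbon kept on ring B as an arylacetic acid. In the forward key step, the N-hydroxyphthalimide ester A8 would be reduced by a low-valent nickel–bipyridine catalyst with zinc. Decarboxylation gives the benzylic radical A10, nickel that has inserted into the C–Br bond of the bromopyrone A9 captures it, and reductive elimination gives the tris-MOM ether A7.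
- In favour: the union is cross-selective by construction, since one partner is a radical precursor and the other a C(sp2)–Br electrophile. It does not depend on the nucleophilicity of ring B and cannot double up the pyrone. On chemoselectivity of the fragment union it is the better of the two.
- Against: benzylic radicals of this kind readily couple with themselves, and A10 is flanked by two ortho substituents. The bromine of A9 lies between a carbonyl and an alkoxy group, which hinders both insertion and capture. The arylacetic acid needs a two-carbon unit on the most hindered ring carbon. Three MOM groups must be removed with acid at the end, with the chroman risk again.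
- Comparison: the chosen bridge formation is a polar, thermodynamically driven two-electron process with few variables. The alternative is a radical–organometallic sequence with more ways to leak. It would also add bromination and protection of the pyrone, construction and activation of the acid, and a final triple deprotection, against steps 6 and 9 of the chosen plan.

Key step: step 5

Remark: 13 is expected as a mixture of double-bond isomers with the Z form predominant; both lead to 16, and the Z form is drawn. The atom mapping of 8, 10 and 20 was checked (the silyloxy carbon becomes the hydroxyl next to the bridge, the methoxy group stays next to the isobutyryl group) and needs no correction.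

## Route

Step 1
Reactants: 1 5-methoxyresorcinol (5-methoxybenzene-1,3-diol); 2 isobutyryl chloride (2-methylpropanoyl chloride)
Product: 3 1-(2,4-dihydroxy-6-methoxyphenyl)-2-methylpropan-1-one
Conditions: AlCl3 (3 equiv), CH2Cl2/PhNO2, 0 °C → rt; aq HCl; chromatography
Reagents that add atoms: none
Why: Friedel–Crafts C-acylation of a very electron-rich arene; attack at the two equivalent carbons para to a hydroxyl (between OH and OMe) is expected to outweigh attack at the single carbon between the two hydroxyls, and the isomers differ in symmetry and hydrogen bonding, so they should separate on silica. The low temperature spares the methyl ether from cleavage by AlCl3.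

Step 2
Reactants: 3 1-(2,4-dihydroxy-6-methoxyphenyl)-2-methylpropan-1-one
Product: 4 1-[4-(tert-butyldimethylsilyloxy)-2-hydroxy-6-methoxyphenyl]-2-methylpropan-1-one
Conditions: TBSCl (1.05 equiv), imidazole, CH2Cl2, 0 °C
Reagents that add atoms: tert-butyldimethylsilyl chloride, CC(C)(C)[Si](C)(C)Cl
Why: Kinetically selective O-silylation of the more acidic, unhindered 4-hydroxyl; the 2-hydroxyl is tied up in a hydrogen bond to the ketone and flanked by the acyl group, so it should remain free.

Step 3
Reactants: 5 2-methylbut-3-en-2-ol
Product: 7 tert-butyl 2-methylbut-3-en-2-yl carbonate, via lithium 2-methylbut-3-en-2-olate 6 (not isolated)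
Conditions: n-BuLi, THF, −78 °C; then Boc2O, −78 °C → rt
Reagents that add atoms: di-tert-butyl dicarbonate, CC(C)(C)OC(=O)OC(=O)OC(C)(C)C
Why: Deprotonation of the tertiary allylic alcohol and O-acylation of the alkoxide (mixed carbonate formation); nothing ionises, so the allyl unit cannot transpose. The tert-butyl carbonate is chosen because the alkoxide it later releases is bulky and spares the aryl silyl ether.

Step 4
Reactants: 4 1-[4-(tert-butyldimethylsilyloxy)-2-hydroxy-6-methoxyphenyl]-2-methylpropan-1-one; 7 tert-butyl 2-methylbut-3-en-2-yl carbonate
Product: 8 1-[4-(tert-butyldimethylsilyloxy)-2-methoxy-6-(2-methylbut-3-en-2-yloxy)phenyl]-2-methylpropan-1-one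
Conditions: Pd(PPh3)4 (5 mol %), 4 Å MS, THF, 0 °C → rt
Reagents that add atoms: none
Why: Tsuji–Trost-type decarboxylative O-allylation: zerovalent palladium ionises 7 to a 1,1-dimethyl-π-allyl palladium cation, CO2 and tert-butoxide, which deprotonates the only free phenol of 4. The phenoxide attacks the more substituted allyl terminus, the usual kinetic outcome for oxygen nucleophiles with this carbonate, and gives the tertiary ether. The silyl ether keeps the more nucleophilic oxygen out of play and the low temperature limits re-ionisation of the product.

Step 5
Reactants: 8 1-[4-(tert-butyldimethylsilyloxy)-2-methoxy-6-(2-methylbut-3-en-2-yloxy)phenyl]-2-methylpropan-1-one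
Product: 10 1-[4-(tert-butyldimethylsilyloxy)-2-hydroxy-6-methoxy-3-(3-methylbut-2-enyl)phenyl]-2-methylpropan-1-one, via 6-prenylcyclohexa-2,4-dienone 9 (not isolated)
Conditions: PhNEt2, 160 °C, Ar, sealed tube
Reagents that add atoms: none
Why: Aromatic Claisen rearrangement: on heating, the O–C(CH3)2 bond breaks while the terminal CH2 of the vinyl group bonds to the hydrogen-bearing ortho carbon in a concerted suprafacial [3,3] shift through a chair-like six-membered transition state, giving dienone 9. 9 enolises at once to phenol 10, whose new hydroxyl is held by a hydrogen bond to the ketone, and the allyl inversion converts the 1,1-dimethylallyl ether into the linear prenyl group. The closest known reaction type is the thermal ortho-Claisen rearrangement of aryl 1,1-dimethylallyl ethers to ortho-prenylphenols. No ring is closed and no stereocentre remains, because the sp3 carbon of 9 is lost on enolisation and the new alkene carries two identical methyl groups. The step needs site selectivity, and the substrate secures it: of the two ortho carbons only one bears hydrogen, a shift to the acyl-bearing carbon is reversible and unproductive, and an onward Cope shift to the para carbon would have to bond through the tertiary allyl terminus and is not expected to compete. The step also needs chemoselectivity against loss of the five-carbon unit and against cyclisation of the ortho-prenylphenol to a chroman; the tertiary ether rearranges at moderate temperature and the basic amine solvent scavenges traces of acid. The silyl ether is thermally inert and meta to the new hydroxyl, so it cannot migrate.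

Step 6
Reactants: 10 1-[4-(tert-butyldimethylsilyloxy)-2-hydroxy-6-methoxy-3-(3-methylbut-2-enyl)phenyl]-2-methylpropan-1-one
Product: 11 1-[2,4-dihydroxy-6-methoxy-3-(3-methylbut-2-enyl)phenyl]-2-methylpropan-1-one
Conditions: TBAF, AcOH, THF, 0 °C
Reagents that add atoms: none
Why: Fluoride-mediated cleavage of an aryl silyl ether; the acetic acid buffer keeps the medium near neutral, so neither phenoxide-driven side reactions nor acid-driven chroman formation is expected, and the prenyl group and ketone are inert.

Step 7
Reactants: 12 3-pentanone
Product: 13 (Z)-3-(trimethylsilyloxy)pent-2-ene
Conditions: TMSCl, NaI, Et3N, MeCN, rt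
Reagents that add atoms: chlorotrimethylsilane, C[Si](C)(C)Cl
Why: Soft enolisation and O-silylation: iodotrimethylsilane formed from TMSCl and NaI activates the carbonyl and Et3N removes the α-proton. The ketone is symmetrical, so there is no regiochemical issue, and the alkene geometry is lost later in the aromatic pyrone.

Step 8
Reactants: 13 (Z)-3-(trimethylsilyloxy)pent-2-ene; 14 malonyl dichloride (propanedioyl dichloride)
Product: 16 6-ethyl-4-hydroxy-5-methyl-2H-pyran-2-one, via 4-methyl-3,5-dioxoheptanoyl chloride 15 (not isolated)
Conditions: Et2O, −78 °C → rt
Reagents that add atoms: none
Why: Effenberger-type pyrone synthesis: C-acylation of the silyl enol ether by one acyl chloride of 14 with loss of chlorosilane gives 15, whose enol oxygen attacks the second acyl chloride to close the six-membered lactone; tautomerisation gives the 4-hydroxy-2-pyrone. Low temperature in ether limits self-condensation of 14.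

Step 9
Reactants: 16 6-ethyl-4-hydroxy-5-methyl-2H-pyran-2-one; 17 N,N-dimethylmethyleneiminium iodide (Eschenmoser's salt); 11 1-[2,4-dihydroxy-6-methoxy-3-(3-methylbut-2-enyl)phenyl]-2-methylpropan-1-one
Product: 20 6-ethyl-4-hydroxy-3-{[2,4-dihydroxy-6-methoxy-5-(2-methylpropanoyl)-3-(3-methylbut-2-enyl)phenyl]methyl}-5-methyl-2H-pyran-2-one, via 3-(dimethylaminomethyl)pyrone 18 (not isolated), via 3-methylenepyran-2,4-dione 19 (not isolated)
Conditions: 16 + 17, MeCN, rt; then 11, 60 °C
Reagents that add atoms: none
Why: Mannich-type three-component methylene bridging of an acylphloroglucinol with a 4-hydroxy-2-pyrone: C3 of 16 is aminomethylated by 17 to give 18, which loses dimethylamine on warming to the strong Michael acceptor 19. The only unsubstituted ring carbon of 11, ortho to one free hydroxyl and para to the other, adds to 19 (Friedel–Crafts-type conjugate addition), and rearomatisation and enolisation give 20. Converting 16 fully into 18 before 11 is added leaves no free pyrone to compete, and the liberated amine keeps the medium from turning acidic.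

## Compound list

1 | 5-methoxyresorcinol (5-methoxybenzene-1,3-diol) | COc1cc(O)cc(O)c1 | starting material
2 | isobutyryl chloride (2-methylpropanoyl chloride) | CC(C)C(Cl)=O | starting material
3 | 1-(2,4-dihydroxy-6-methoxyphenyl)-2-methylpropan-1-one | COc1cc(O)cc(O)c1C(=O)C(C)C | intermediate
4 | 1-[4-(tert-butyldimethylsilyloxy)-2-hydroxy-6-methoxyphenyl]-2-methylpropan-1-one | COc1cc(O[Si](C)(C)C(C)(C)C)cc(O)c1C(=O)C(C)C | intermediate
5 | 2-methylbut-3-en-2-ol | CC(C)(O)C=C | starting material
6 | lithium 2-methylbut-3-en-2-olate (formed in the flask) | [Li+].[O-]C(C)(C)C=C | intermediate
7 | tert-butyl 2-methylbut-3-en-2-yl carbonate | CC(C)(C)OC(=O)OC(C)(C)C=C | intermediate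
8 | 1-[4-(tert-butyldimethylsilyloxy)-2-methoxy-6-(2-methylbut-3-en-2-yloxy)phenyl]-2-methylpropan-1-one | COc1cc(O[Si](C)(C)C(C)(C)C)cc(OC(C)(C)C=C)c1C(=O)C(C)C | intermediate
9 | 5-(tert-butyldimethylsilyloxy)-3-methoxy-6-(3-methylbut-2-enyl)-2-(2-methylpropanoyl)cyclohexa-2,4-dien-1-one (racemic, formed in the flask) | COC1=C(C(=O)C(C)C)C(=O)C(CC=C(C)C)C(O[Si](C)(C)C(C)(C)C)=C1 | intermediate
10 | 1-[4-(tert-butyldimethylsilyloxy)-2-hydroxy-6-methoxy-3-(3-methylbut-2-enyl)phenyl]-2-methylpropan-1-one | COc1cc(O[Si](C)(C)C(C)(C)C)c(CC=C(C)C)c(O)c1C(=O)C(C)C | intermediate
11 | 1-[2,4-dihydroxy-6-methoxy-3-(3-methylbut-2-enyl)phenyl]-2-methylpropan-1-one | COc1cc(O)c(CC=C(C)C)c(O)c1C(=O)C(C)C | intermediate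
12 | 3-pentanone | CCC(=O)CC | starting material
13 | (Z)-3-(trimethylsilyloxy)pent-2-ene (E isomer expected as minor component) | C/C=C(/CC)O[Si](C)(C)C | intermediate
14 | malonyl dichloride (propanedioyl dichloride) | O=C(Cl)CC(=O)Cl | starting material
15 | 4-methyl-3,5-dioxoheptanoyl chloride (racemic, formed in the flask) | CCC(=O)C(C)C(=O)CC(=O)Cl | intermediate
16 | 6-ethyl-4-hydroxy-5-methyl-2H-pyran-2-one | CCc1oc(=O)cc(O)c1C | intermediate
17 | N,N-dimethylmethyleneiminium iodide (Eschenmoser's salt) | C=[N+](C)C.[I-] | starting material
18 | 3-[(dimethylamino)methyl]-6-ethyl-4-hydroxy-5-methyl-2H-pyran-2-one (formed in the flask) | CCc1oc(=O)c(CN(C)C)c(O)c1C | intermediate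
19 | 6-ethyl-5-methyl-3-methylidene-2H-pyran-2,4(3H)-dione (formed in the flask) | CCC1=C(C)C(=O)C(=C)C(=O)O1 | intermediate
20 | 6-ethyl-4-hydroxy-3-{[2,4-dihydroxy-6-methoxy-5-(2-methylpropanoyl)-3-(3-methylbut-2-enyl)phenyl]methyl}-5-methyl-2H-pyran-2-one | CCc1oc(=O)c(Cc2c(O)c(CC=C(C)C)c(O)c(C(=O)C(C)C)c2OC)c(O)c1C | target

## Step count and risk

Total: 9 steps. Longest linear sequence: 6 steps from 1 (steps 1, 2, 4, 5, 6, 9); step 3 and steps 7–8 are side branches that feed steps 4 and 9.

Step 5 (key step). The most likely failure is fragmentation of the tertiary allyl ether instead of rearrangement: the aryloxy group ortho to the ketone is a fairly good leaving group, so heterolysis or a retro-ene loss of the five-carbon unit can compete, especially with traces of acid. Acid would also drive cyclisation of the product onto the new hydroxyl. Fallback: starting from 3, the phenoxide is C-prenylated directly with prenyl bromide in aqueous KOH at 0 °C. Attack through the carbon between the two oxygens gives 11 and the route is rejoined at 11. This replaces intramolecular delivery by an intermolecular nuclear alkylation; site selectivity would be modest, and material alkylated at the other free carbon or at oxygen would have to be separated. It makes no compound outside the list (F0).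

Step 1. The likely problems are insufficient regioselectivity (acylation between the two hydroxyls competes with acylation between hydroxyl and methoxy) and cleavage of the methyl ether ortho to the new ketone by AlCl3 if the mixture warms. Fallback: starting from 2, the symmetrical phenol phloroglucinol F1 is acylated under the same Friedel–Crafts conditions to 1-(2,4,6-trihydroxyphenyl)-2-methylpropan-1-one F2, where no regiochemical choice exists. The non-chelated para hydroxyl is silylated (TBSCl, imidazole) to 1-[4-(tert-butyldimethylsilyloxy)-2,6-dihydroxyphenyl]-2-methylpropan-1-one F3. One of the two equivalent ortho hydroxyls is then methylated under Mitsunobu conditions (MeOH, PPh3, DIAD, THF), which should stop after one alkylation because the remaining hydroxyl is locked by the ketone. The route is rejoined at 4.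

Step 4. The phenoxide of 4 is hydrogen-bonded and hindered, so capture of the π-allyl cation may be slow. The product ether can re-ionise on palladium and drift to the linear O-prenyl isomer or to C-allylation, and the tert-butoxide released may transfer or cleave the silyl group para to the ketone. Fallback: starting from 4, the phenol is alkylated with 3-chloro-3-methylbut-1-yne (CuCl2 catalytic, DBU, MeCN, 0 °C), a copper-mediated propargylic substitution that can only give the tertiary ether, to form 1-[4-(tert-butyldimethylsilyloxy)-2-methoxy-6-(2-methylbut-3-yn-2-yloxy)phenyl]-2-methylpropan-1-one F4. Semihydrogenation of the alkyne (H2, Pd/CaCO3 poisoned with Pb(OAc)2, quinoline, EtOAc) then gives 8, where the route is rejoined.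

Step 9. The danger is mis-routing of the one-carbon unit: a second molecule of 16 may add to 19 faster than the ring carbon of 11 does, and 11, deactivated by its acyl group, may react slowly at carbon. Fallback: the polarity is reversed. Starting from 11, the free ring carbon is aminomethylated first with 17 (CH2Cl2, rt) to give 1-[3-[(dimethylamino)methyl]-4,6-dihydroxy-2-methoxy-5-(3-methylbut-2-enyl)phenyl]-2-methylpropan-1-one F5. Heating F5 with 16 in dioxane at 100 °C expels dimethylamine to give the ortho-quinone methide 3-hydroxy-5-methoxy-6-methylidene-2-(3-methylbut-2-enyl)-4-(2-methylpropanoyl)cyclohexa-2,4-dien-1-one F6, which the strongly nucleophilic C3 of 16 traps by conjugate addition. The route is rejoined at 20. In this order the bridge carbon is already attached to ring B, so the pyrone cannot double up on it.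

## Further compounds

F0 | step 5 | none | none
F1 | step 1 | phloroglucinol (benzene-1,3,5-triol) | Oc1cc(O)cc(O)c1
F2 | step 1 | 1-(2,4,6-trihydroxyphenyl)-2-methylpropan-1-one | CC(C)C(=O)c1c(O)cc(O)cc1O
F3 | step 1 | 1-[4-(tert-butyldimethylsilyloxy)-2,6-dihydroxyphenyl]-2-methylpropan-1-one | CC(C)C(=O)c1c(O)cc(O[Si](C)(C)C(C)(C)C)cc1O
F4 | step 4 | 1-[4-(tert-butyldimethylsilyloxy)-2-methoxy-6-(2-methylbut-3-yn-2-yloxy)phenyl]-2-methylpropan-1-one | COc1cc(O[Si](C)(C)C(C)(C)C)cc(OC(C)(C)C#C)c1C(=O)C(C)C
F5 | step 9 | 1-[3-[(dimethylamino)methyl]-4,6-dihydroxy-2-methoxy-5-(3-methylbut-2-enyl)phenyl]-2-methylpropan-1-one | COc1c(CN(C)C)c(O)c(CC=C(C)C)c(O)c1C(=O)C(C)C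
F6 | step 9 | 3-hydroxy-5-methoxy-6-methylidene-2-(3-methylbut-2-enyl)-4-(2-methylpropanoyl)cyclohexa-2,4-dien-1-one | COC1=C(C(=O)C(C)C)C(O)=C(CC=C(C)C)C(=O)C1=C
A1 | alternative 1 | 6-ethyl-4-hydroxy-3-{[2,4-bis(methoxymethoxy)-6-methoxy-5-(2-methylpropanoyl)-3-(3-methylbut-2-enyl)phenyl]methyl}-5-methyl-2H-pyran-2-one | CCc1oc(=O)c(Cc2c(OCOC)c(CC=C(C)C)c(OCOC)c(C(=O)C(C)C)c2OC)c(O)c1C
A2 | alternative 1 | 2-{[2,4-bis(methoxymethoxy)-6-methoxy-5-(2-methylpropanoyl)-3-(3-methylbut-2-enyl)phenyl]methyl}propanedioyl dichloride | COCOc1c(CC=C(C)C)c(OCOC)c(C(=O)C(C)C)c(OC)c1CC(C(=O)Cl)C(=O)Cl
A3 | alternative 2 | 1-[2-hydroxy-6-methoxy-4-(methoxymethoxy)-3-(3-methylbut-2-enyl)phenyl]-2-methylpropan-1-one | COCOc1cc(OC)c(C(=O)C(C)C)c(O)c1CC=C(C)C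
A4 | alternative 2 | 3-methoxy-5-(methoxymethoxy)-6-(3-methylbut-2-enyl)-2-(trimethylsilyl)phenyl trifluoromethanesulfonate | COc1cc(OCOC)c(CC=C(C)C)c(OS(=O)(=O)C(F)(F)F)c1[Si](C)(C)C
A5 | alternative 2 | 1,2-didehydro-3-methoxy-5-(methoxymethoxy)-6-(3-methylbut-2-enyl)benzene (aryne) | COC1=CC(OCOC)=C(CC=C(C)C)C#C1
A6 | alternative 2 | isobutyric acid (2-methylpropanoic acid) | CC(C)C(=O)O
A7 | alternative 3 | 6-ethyl-4-(methoxymethoxy)-3-{[2,4-bis(methoxymethoxy)-6-methoxy-5-(2-methylpropanoyl)-3-(3-methylbut-2-enyl)phenyl]methyl}-5-methyl-2H-pyran-2-one | CCc1oc(=O)c(Cc2c(OCOC)c(CC=C(C)C)c(OCOC)c(C(=O)C(C)C)c2OC)c(OCOC)c1C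
A8 | alternative 3 | 1,3-dioxoisoindolin-2-yl 2-[2,4-bis(methoxymethoxy)-6-methoxy-5-(2-methylpropanoyl)-3-(3-methylbut-2-enyl)phenyl]acetate | COCOc1c(CC=C(C)C)c(OCOC)c(C(=O)C(C)C)c(OC)c1CC(=O)ON1C(=O)c2ccccc2C1=O
A9 | alternative 3 | 3-bromo-6-ethyl-4-(methoxymethoxy)-5-methyl-2H-pyran-2-one | CCc1oc(=O)c(Br)c(OCOC)c1C
A10 | alternative 3 | [2,4-bis(methoxymethoxy)-6-methoxy-5-(2-methylpropanoyl)-3-(3-methylbut-2-enyl)phenyl]methyl radical | [CH2]c1c(OCOC)c(CC=C(C)C)c(OCOC)c(C(=O)C(C)C)c1OC
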